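A direct plan would make ring C first and ring A last. The enolate of ketone A1 would be C-acylated with a β-ethoxyacryloyl chloride and cyclised to the 2-aryl-4-pyranone A2. A2 would be lithiated at C6, added to dimethyl squarate A3 and O-methylated to cyclobutenone A4. Heating A4 would give a dienylketene that closes ring A by 6π electrocyclisation to the benzyl-protected flavone A5, which would then be hydrogenolysed. Its weakest points would be:
(a) the lithiation of A2 and its trapping: a 4-pyranone is a conjugate acceptor that amide bases can open, the benzyl ethers offer benzylic C–H, and the pyranone carbonyl competes for the methylating agent;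
(b) the thermal ring expansion of A4: the only event that forms ring A would rest on the sense of rotation of the cyclobutenone opening and on a ketene attacking an electron-poor pyranone carbon, without close precedent and on the most advanced material;
(c) the enolate C-acylation: O-acylation and double acylation would compete at the foot of a wholly linear sequence.

Plan of the new route. The retrosynthesis removes three O-alkyl groups (5-OMe and two isopropyl ethers on ring B), then cuts ring C at C4–C4a, C8a–O1 and O1–C2. This leads to the symmetric 3,4,5,6-tetramethoxybenzyne (ring A) and an arylpropiolic acid (C2, C3, C4 and ring B). Rings A and B are bought as benzenes, and ring C arises last, in one operation. The enabling feature is ring A: four contiguous oxygens on C5–C8 beside the ortho C/O pair at C4a/C8a. As the tetramethyl ether, the aryne C4a≡C8a has a mirror plane, so its insertion into the C–O bond of the acid has no regiochemistry to control; the C5 oxygen is singled out afterwards by its peri position to C4=O. No pyranone is metalated, no cyclobutenone is opened, and no ring closure rests on an electrocyclisation.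

Key step: step 7

Remark: 1,2,3,4-tetramethoxybenzene is taken as a catalogue compound, and the target is achiral, so no stereocentre has to be set.

Step 1
Reactants: 1 1,2,3,4-tetramethoxybenzene
Product: 4 2,3,4,5-tetramethoxyphenol, via aryllithium 2 (not isolated), via arylboronate 3 (not isolated)
Conditions: n-BuLi (1.2 equiv), TMEDA (1.2 equiv), THF, 0 °C → rt; B(OMe)3 (2 equiv), −78 °C → rt; AcOH, 30% aq H2O2, 0 °C → rt
Reagents that add atoms: hydrogen peroxide, OO
Why: Directed ortho-metalation by the flanking OMe groups at the only kind of ring C–H present (the two are equivalent), followed by borylation and boronate oxidation (1,2-shift of aryl from boron to oxygen), adds the fifth ring oxygen, which will become the leaving group of the aryne precursor.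

Step 2
Reactants: 4 2,3,4,5-tetramethoxyphenol
Product: 5 2-bromo-3,4,5,6-tetramethoxyphenol
Conditions: NBS (1.0 equiv), CH2Cl2 (anhydrous, dark), −78 → 0 °C
Reagents that add atoms: N-bromosuccinimide, O=C1CCC(=O)N1Br
Why: Electrophilic aromatic bromination of a phenol at its single free ring position, which is ortho to OH, run cold and anhydrous so that substitution should outrun oxidation of the para-methoxyphenol.

Step 3
Reactants: 5 2-bromo-3,4,5,6-tetramethoxyphenol
Product: 8 3,4,5,6-tetramethoxy-2-(trimethylsilyl)phenyl trifluoromethanesulfonate, via silyl ether 6 (not isolated), via lithium phenoxide 7 (not isolated)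
Conditions: HMDS (1.2 equiv), THF, 65 °C, then evaporate; n-BuLi (1.1 equiv), THF, −100 → −78 °C; Tf2O (1.2 equiv), −100 °C → rt
Reagents that add atoms: hexamethyldisilazane, C[Si](C)(C)N[Si](C)(C)C; trifluoromethanesulfonic anhydride, O=S(=O)(OS(=O)(=O)C(F)(F)F)C(F)(F)F
Why: The standard one-flask route to ortho-silylaryl triflates, in which O-silylation, bromine–lithium exchange and a 1,3 O→C silyl shift (retro-Brook rearrangement) place silicon on the former C–Br carbon and triflation of phenoxide 7 completes a fluoride-triggered aryne precursor whose two oxygen-free ring carbons are the future C4a and C8a.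

Step 4
Reactants: 9 2,4-dihydroxybenzaldehyde
Product: 10 2,4-di(propan-2-yloxy)benzaldehyde
Conditions: 2-bromopropane (3 equiv), K2CO3 (3 equiv), DMF, 70 °C
Reagents that add atoms: 2-bromopropane, CC(C)Br
Why: Williamson ether synthesis with heat and excess base so that the hydrogen-bonded 2-OH is alkylated as well, isopropyl ethers being chosen because they should survive n-BuLi and CsF at 125 °C and leave under the same BCl3 treatment that removes the peri-methyl group.

Step 5
Reactants: 10 2,4-di(propan-2-yloxy)benzaldehyde
Product: 11 1-(2,2-dibromoethenyl)-2,4-di(propan-2-yloxy)benzene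
Conditions: CBr4 (1.5 equiv), PPh3 (3 equiv), CH2Cl2, 0 °C
Reagents that add atoms: carbon tetrabromide, BrC(Br)(Br)Br
Why: Corey–Fuchs dibromoolefination (Wittig-type reaction of the ylide Ph3P=CBr2 made in the flask), which adds the carbon that becomes C3 of the flavone while the aldehyde carbon becomes C2.

Step 6
Reactants: 11 1-(2,2-dibromoethenyl)-2,4-di(propan-2-yloxy)benzene
Product: 14 3-[2,4-di(propan-2-yloxy)phenyl]prop-2-ynoic acid, via bromoalkyne 12 (not isolated), via lithium acetylide 13 (not isolated)
Conditions: n-BuLi (2.1 equiv), THF, −78 °C; CO2 (dry gas), −78 °C → rt; aq HCl to pH 2, 0 °C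
Reagents that add atoms: carbon dioxide, O=C=O
Why: Second stage of the Corey–Fuchs sequence, in which dehydrobromination to bromoalkyne 12 and bromine–lithium exchange give acetylide 13, whose carboxylation supplies the carbon that becomes C4 and whose acidification releases the acid.

Step 7
Reactants: 8 3,4,5,6-tetramethoxy-2-(trimethylsilyl)phenyl trifluoromethanesulfonate; 14 3-[2,4-di(propan-2-yloxy)phenyl]prop-2-ynoic acid
Product: 18 5,6,7,8-tetramethoxy-2-[2,4-di(propan-2-yloxy)phenyl]-4H-chromen-4-one, via aryne 15 (not isolated), via arylcesium 16 (not isolated), via ynone phenoxide 17 (not isolated)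
Conditions: 14 (1.0 equiv), 8 (1.5 equiv), CsF (4 equiv), THF (0.05 M), sealed tube, 125 °C
Reagents that add atoms: none
Why: Fluoride removes the silyl group of 8 and triflate leaves to give aryne 15, the cesium carboxylate of 14 adds through oxygen to one aryne carbon, and the aryl anion 16, ortho to the new acyloxy group, attacks the ester carbonyl (4-exo-trig, a benzoxetene alkoxide) and opens to the ortho-acylphenoxide 17, a net insertion of the aryne into the C–O bond of the acid that forms the C4–C4a and C8a–O1 bonds in one event. Ring C then closes by 6-endo-dig oxa-Michael addition of the C8a phenoxide to the ynone β-carbon (O1–C2 bond), and protonation at C3 gives the aromatic γ-pyrone, with no stereocentre formed. The closest known reaction type is the fluoride-induced C–O insertion of arynes into carboxylic acids, which with 3-arylpropiolic acids delivers flavones directly. The selectivity usually at stake, which aryne carbon takes oxygen and which takes the acyl group, does not arise, because 15 has a mirror plane through the midpoints of the C4a≡C8a and C6–C7 bonds and both modes of addition give the same product; each aryne carbon is flanked by OMe, so the anion forms next to an inductively stabilising methoxy group whichever carbon is attacked. What the step still needs is acyl transfer ahead of protonation of 16 (aprotic THF, high temperature, no proton source beyond the transient HF) and 6-endo ahead of 5-exo closure of 17 (the β-carbon is the conjugate position, and the aurone mode would be anti-Michael). The isopropyl ether at C2' keeps the ring B oxygen from competing for the ynone.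

Step 8
Reactants: 18 5,6,7,8-tetramethoxy-2-[2,4-di(propan-2-yloxy)phenyl]-4H-chromen-4-one
Product: 19 Tamadone, 2-(2,4-dihydroxyphenyl)-5-hydroxy-6,7,8-trimethoxy-4H-chromen-4-one
Conditions: BCl3 (1 M in CH2Cl2, 6 equiv), CH2Cl2, −78 → 0 °C; MeOH; aq HCl–THF, 50 °C
Reagents that add atoms: none
Why: Lewis-acid ether cleavage in which BCl3 should ionise the two secondary (isopropyl) aryl ethers and remove only the methyl group whose oxygen is held with C4=O in a six-membered boron chelate (the peri 5-OMe), the unchelated 6-, 7- and 8-methyl ethers being inert at this temperature, while a Wessely–Moser-type opening and reclosure of ring C would be degenerate because C6 and C8 carry the same group.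

Compound list
1 | 1,2,3,4-tetramethoxybenzene | COc1ccc(OC)c(OC)c1OC | starting material
2 | (2,3,4,5-tetramethoxyphenyl)lithium (not isolated) | [Li]c1cc(OC)c(OC)c(OC)c1OC | intermediate
3 | dimethyl (2,3,4,5-tetramethoxyphenyl)boronate (not isolated) | COB(OC)c1cc(OC)c(OC)c(OC)c1OC | intermediate
4 | 2,3,4,5-tetramethoxyphenol | COc1cc(O)c(OC)c(OC)c1OC | intermediate
5 | 2-bromo-3,4,5,6-tetramethoxyphenol | COc1c(Br)c(O)c(OC)c(OC)c1OC | intermediate
6 | (2-bromo-3,4,5,6-tetramethoxyphenoxy)trimethylsilane (not isolated) | COc1c(Br)c(O[Si](C)(C)C)c(OC)c(OC)c1OC | intermediate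
7 | lithium 3,4,5,6-tetramethoxy-2-(trimethylsilyl)phenoxide (not isolated) | COc1c([Si](C)(C)C)c(O[Li])c(OC)c(OC)c1OC | intermediate
8 | 3,4,5,6-tetramethoxy-2-(trimethylsilyl)phenyl trifluoromethanesulfonate | COc1c([Si](C)(C)C)c(OS(=O)(=O)C(F)(F)F)c(OC)c(OC)c1OC | intermediate
9 | 2,4-dihydroxybenzaldehyde | O=Cc1ccc(O)cc1O | starting material
10 | 2,4-di(propan-2-yloxy)benzaldehyde | CC(C)Oc1ccc(C=O)c(OC(C)C)c1 | intermediate
11 | 1-(2,2-dibromoethenyl)-2,4-di(propan-2-yloxy)benzene | CC(C)Oc1ccc(C=C(Br)Br)c(OC(C)C)c1 | intermediate
12 | 1-(bromoethynyl)-2,4-di(propan-2-yloxy)benzene (not isolated) | CC(C)Oc1ccc(C#CBr)c(OC(C)C)c1 | intermediate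
13 | {[2,4-di(propan-2-yloxy)phenyl]ethynyl}lithium (not isolated) | CC(C)Oc1ccc(C#C[Li])c(OC(C)C)c1 | intermediate
14 | 3-[2,4-di(propan-2-yloxy)phenyl]prop-2-ynoic acid | CC(C)Oc1ccc(C#CC(=O)O)c(OC(C)C)c1 | intermediate
15 | 3,4,5,6-tetramethoxybenzyne (not isolated) | COC1=C(OC)C(OC)=C(OC)C#C1 | intermediate
16 | 2-cesio-3,4,5,6-tetramethoxyphenyl 3-[2,4-di(propan-2-yloxy)phenyl]prop-2-ynoate (not isolated) | COc1c(OC)c(OC)c(OC(=O)C#Cc2ccc(OC(C)C)cc2OC(C)C)c([Cs])c1OC | intermediate
17 | cesium 2-{3-[2,4-di(propan-2-yloxy)phenyl]prop-2-ynoyl}-3,4,5,6-tetramethoxyphenoxide (not isolated) | COc1c(OC)c(OC)c(C(=O)C#Cc2ccc(OC(C)C)cc2OC(C)C)c(O[Cs])c1OC | intermediate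
18 | 5,6,7,8-tetramethoxy-2-[2,4-di(propan-2-yloxy)phenyl]-4H-chromen-4-one | COc1c(OC)c(OC)c2c(=O)cc(-c3ccc(OC(C)C)cc3OC(C)C)oc2c1OC | intermediate
19 | Tamadone, 2-(2,4-dihydroxyphenyl)-5-hydroxy-6,7,8-trimethoxy-4H-chromen-4-one (achiral) | COc1c(OC)c(O)c2c(=O)cc(-c3ccc(O)cc3O)oc2c1OC | target

Total step count: 8. Longest linear sequence: 5 steps (steps 1, 2, 3, 7, 8; the other branch, steps 4, 5, 6, 7, 8, is equally long).

Steps most likely to fail

Step 7 (aryne C–O insertion and ring closure). Protonation of the aryl anion, or its conjugate addition to the alkyne, may outrun acyl transfer, and the electron-rich propiolic acid may lose CO2 at 125 °C before it is arylated. The fallback is a palladium-catalysed carbonylative alkynylation and cyclisation that sets out from phenol 4 and dibromoalkene 11. Phenol 4 would be iodinated (NIS, CH2Cl2, −40 °C) to 2-iodo-3,4,5,6-tetramethoxyphenol F1. Dibromoalkene 11 would be converted (n-BuLi, THF, −78 °C, then aq NH4Cl in place of CO2) into 1-ethynyl-2,4-di(propan-2-yloxy)benzene F2. Coupling of F1, F2 and CO (1–20 bar) with PdCl2(dppf) (5 mol %) in Et2NH at 60–120 °C would pass through the ortho-hydroxyaryl ynone, 1-(2-hydroxy-3,4,5,6-tetramethoxyphenyl)-3-[2,4-di(propan-2-yloxy)phenyl]prop-2-yn-1-one F3. Under the basic conditions F3 closes in the same flask by 6-endo oxa-Michael addition, and the route is rejoined at flavone 18.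

Step 8 (global dealkylation). A second methyl group, the 6-OMe beside the boron-bound C5 oxygen, may be lost, or the hindered 2'-isopropyl ether may be cleaved incompletely, when one reagent has to do both jobs. The fallback separates the two dealkylations by mechanism, setting out from 18. MgI2 (etherate, 2 equiv, toluene–Et2O, 60 °C) would cleave only the methyl ether that can sit in a six-membered magnesium chelate with C4=O (iodide SN2 at the activated methyl), giving 5-hydroxy-6,7,8-trimethoxy-2-[2,4-di(propan-2-yloxy)phenyl]-4H-chromen-4-one F4. The two secondary ethers of F4 would then be ionised at low temperature (BCl3, 3 equiv, CH2Cl2, −78 → −30 °C), where unchelated aryl methyl ethers do not react, to reach target 19.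

Step 2 (bromination of the electron-rich phenol). The brominating agent may oxidise the para-methoxyphenol instead of substituting its single free position, which would also starve the halogen–lithium exchange of step 3. The fallback is carbamate-directed ortho-metalation, which brings in silicon without any halogenation; it sets out from 4 and returns at 8, so steps 2 and 3 are both bypassed. Isopropyl isocyanate (Et3N cat., CH2Cl2, rt) would give 2,3,4,5-tetramethoxyphenyl N-(propan-2-yl)carbamate F5. The N–H would be masked in the flask (TBSOTf, TMEDA, Et2O) as 2,3,4,5-tetramethoxyphenyl N-(tert-butyldimethylsilyl)-N-(propan-2-yl)carbamate F6. Lithiation at the only ring C–H, which is flanked by the carbamate and an OMe group (n-BuLi, TMEDA, −78 °C), then TMSCl and an acidic work-up would give 2,3,4,5-tetramethoxy-6-(trimethylsilyl)phenyl N-(propan-2-yl)carbamate F7. DBU and Et2NH (MeCN, 40 °C) would release 3,4,5,6-tetramethoxy-2-(trimethylsilyl)phenol F8, which PhNTf2 would triflate in the same flask to the aryne precursor 8.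

Further compounds
F1 | step 7 | 2-iodo-3,4,5,6-tetramethoxyphenol | COc1c(I)c(O)c(OC)c(OC)c1OC
F2 | step 7 | 1-ethynyl-2,4-di(propan-2-yloxy)benzene | CC(C)Oc1ccc(C#C)c(OC(C)C)c1
F3 | step 7 | 1-(2-hydroxy-3,4,5,6-tetramethoxyphenyl)-3-[2,4-di(propan-2-yloxy)phenyl]prop-2-yn-1-one | COc1c(OC)c(OC)c(C(=O)C#Cc2ccc(OC(C)C)cc2OC(C)C)c(O)c1OC
F4 | step 8 | 5-hydroxy-6,7,8-trimethoxy-2-[2,4-di(propan-2-yloxy)phenyl]-4H-chromen-4-one | COc1c(OC)c(O)c2c(=O)cc(-c3ccc(OC(C)C)cc3OC(C)C)oc2c1OC
F5 | step 2 | 2,3,4,5-tetramethoxyphenyl N-(propan-2-yl)carbamate | COc1cc(OC(=O)NC(C)C)c(OC)c(OC)c1OC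
F6 | step 2 | 2,3,4,5-tetramethoxyphenyl N-(tert-butyldimethylsilyl)-N-(propan-2-yl)carbamate | COc1cc(OC(=O)N(C(C)C)[Si](C)(C)C(C)(C)C)c(OC)c(OC)c1OC
F7 | step 2 | 2,3,4,5-tetramethoxy-6-(trimethylsilyl)phenyl N-(propan-2-yl)carbamate | COc1c([Si](C)(C)C)c(OC(=O)NC(C)C)c(OC)c(OC)c1OC
F8 | step 2 | 3,4,5,6-tetramethoxy-2-(trimethylsilyl)phenol | COc1c([Si](C)(C)C)c(O)c(OC)c(OC)c1OC
A1 | direct plan | 1-[2,4-bis(benzyloxy)phenyl]ethan-1-one | CC(=O)c1ccc(OCc2ccccc2)cc1OCc1ccccc1
A2 | direct plan | 2-[2,4-bis(benzyloxy)phenyl]-4H-pyran-4-one | O=c1ccoc(-c2ccc(OCc3ccccc3)cc2OCc2ccccc2)c1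
A3 | direct plan | dimethyl squarate (3,4-dimethoxycyclobut-3-ene-1,2-dione) | COC1=C(OC)C(=O)C1=O
A4 | direct plan | 4-{6-[2,4-bis(benzyloxy)phenyl]-4-oxo-4H-pyran-2-yl}-2,3,4-trimethoxycyclobut-2-en-1-one (racemic) | COC1=C(OC)C(OC)(c2cc(=O)cc(-c3ccc(OCc4ccccc4)cc3OCc3ccccc3)o2)C1=O
A5 | direct plan | 2-[2,4-bis(benzyloxy)phenyl]-5-hydroxy-6,7,8-trimethoxy-4H-chromen-4-one | COc1c(OC)c(O)c2c(=O)cc(-c3ccc(OCc4ccccc4)cc3OCc3ccccc3)oc2c1OC
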